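**Plan**
Retrosynthesis: the isoflavone pyranone is opened at O1–C2, C2–C3 and C4–C4a (one-carbon unit, arylacetyl unit, phenol), the flavone pyranone at O1–C2 and C2–C3 (Claisen), and the central anisole ring B at C2'–C3' and C4'–C5', which leads back to methyl coumalate and an aryl methoxyalkyne; the alkyne–aryl bond is cut last.
Enabling feature: ring B is a benzene with flavone C2 at C1', the hindered phloroglucinol ring (isoflavone C8) at C3' and OMe at C4'; a 5-carboxy-2-pyrone (ester carbon to C1') and an alkyne Ar–C≡C–OMe (aryl carbon to C3', methoxy carbon to C4') deliver exactly this 1,3,4 pattern after loss of CO2.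
Forward: the phloroglucinol ring is differentiated (one MOM, two benzyl ethers), iodinated and alkynylated; ring B is built by the cycloaddition; the flavone pyranone is then made from the benzoate, the isoflavone pyranone is closed last at the MOM-marked oxygen, and hydrogenolysis frees the four phenols.
Stereochemistry: the target has no stereocentre; the only stereocentres on the way (bridgeheads of the cycloadduct) vanish with CO2.

Key step: step 5

Assumption: the target structure carries no stereodescriptor, so the biaryl axis is treated as not configurationally defined and no atropselective step is planned.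

Step 1
Reactants: 1 3,5-bis(benzyloxy)phenol
Product: 2 1,3-bis(benzyloxy)-5-(methoxymethoxy)benzene
Conditions: MOMCl, i-Pr2NEt, CH2Cl2, 0 °C → rt
Reagents that add atoms: chloromethyl methyl ether, COCCl
Why: Williamson-type O-alkylation of the only free phenol gives the acetal that later marks the oxygen destined to become O1 of the isoflavone and directs the metalation.

Step 2
Reactants: 2 1,3-bis(benzyloxy)-5-(methoxymethoxy)benzene
Product: 4 1,5-bis(benzyloxy)-2-iodo-3-(methoxymethoxy)benzene, via aryllithium 3 (not isolated)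
Conditions: n-BuLi, THF, 0 °C; then I2, −78 °C → rt
Reagents that add atoms: iodine, II
Why: Directed ortho-metalation, in which the chelating MOM acetal should steer n-BuLi to the proton between OMOM and a benzyloxy group (two equivalent sites) rather than to the one between the two benzyloxy groups, followed by iodine quench of the aryllithium.

Step 3
Reactants: 5 trichloroethylene
Product: 7 (E)-1,2-dichloro-1-methoxyethene, via dichloroethyne 6 (not isolated)
Conditions: KOMe, THF, −50 °C → rt; distillation
Reagents that add atoms: potassium methoxide, C[O-].[K+]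
Why: Base-induced dehydrochlorination to dichloroethyne (kept in solution) and anti addition of methoxide, the standard entry to 1,2-dichlorovinyl ethers, should give the E ether after protonation of the vinyl anion by fresh trichloroethylene.

Step 4
Reactants: 7 (E)-1,2-dichloro-1-methoxyethene; 4 1,5-bis(benzyloxy)-2-iodo-3-(methoxymethoxy)benzene
Product: 11 1,5-bis(benzyloxy)-2-(methoxyethynyl)-3-(methoxymethoxy)benzene, via chloro(methoxy)ethyne 8 (not isolated), via lithium methoxyacetylide 9 (not isolated), via methoxyethynylzinc chloride 10 (not isolated)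
Conditions: 7, n-BuLi (2 equiv), THF, −78 → −40 °C; ZnCl2, −78 → 0 °C; then 4, Pd(PPh3)4 (cat.), THF, rt → 50 °C; filtration through basic alumina
Reagents that add atoms: none
Why: Dehydrochlorination and chlorine–lithium exchange give the lithium alkoxyacetylide, which after transmetalation to zinc should undergo Negishi coupling with the aryl iodide, the small linear alkynyl group tolerating the two ortho substituents.

Step 5
Reactants: 11 1,5-bis(benzyloxy)-2-(methoxyethynyl)-3-(methoxymethoxy)benzene; 12 methyl coumalate (methyl 2-oxo-2H-pyran-5-carboxylate)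
Product: 14 methyl 3-[2,4-bis(benzyloxy)-6-(methoxymethoxy)phenyl]-4-methoxybenzoate, via bicyclic lactone cycloadduct 13 (not isolated)
Conditions: 12 (1.5 equiv), toluene, 110 °C, sealed tube
Reagents that add atoms: none
Why: The electron-poor 2-pyrone 12 acts as the diene (C3 to C6) in an inverse-electron-demand Diels–Alder reaction with the electron-rich alkyne 11; bond formation is asynchronous, the aryl-bearing alkyne carbon (made nucleophilic by the methoxy oxygen) attacking pyrone C6 and the methoxy-bearing carbon closing onto C3, and the resulting bicyclic lactone 13 loses CO2 by a retro-(4+2) step and is aromatic at once. The closest known reaction type is the cycloaddition of methyl coumalate with ynamines, ketene acetals and alkoxyalkynes, which gives substituted benzoates after CO2 extrusion. Ring B is closed by an intermolecular (4+2) cycloaddition that forms C2'–C3' and C4'–C5' in one operation, the carbocycle being made of four pyrone carbons and the two alkyne carbons. The two bridgehead stereocentres of 13 arise as a racemate without control and are destroyed on aromatisation, so no stereocentre has to be set. The step needs regioselectivity (methoxy para and aryl meta to the ester), which is secured by matching the polarisation of the ynol ether with the electrophilic C6 (beta to the ester) of the coumalate; the hindered aryl carbon meets an unsubstituted CH terminus, so the two ortho ethers should be tolerated. A methyl ynol ether has no beta-hydrogen in its O-alkyl group and cannot fragment to a ketene by a retro-ene path, so it should survive the heating.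

Step 6
Reactants: 15 1-(2,4,6-trihydroxyphenyl)ethanone
Product: 16 1-[2,4-bis(benzyloxy)-6-hydroxyphenyl]ethanone
Conditions: BnBr (2.1 equiv), K2CO3, DMF, rt
Reagents that add atoms: benzyl bromide, BrCc1ccccc1
Why: Williamson benzylation takes the two more acidic, non-chelated hydroxyls and should leave the hydroxyl hydrogen-bonded to the ketone free, as needed for the later ring closure.

Step 7
Reactants: 16 1-[2,4-bis(benzyloxy)-6-hydroxyphenyl]ethanone; 14 methyl 3-[2,4-bis(benzyloxy)-6-(methoxymethoxy)phenyl]-4-methoxybenzoate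
Product: 18 1-[2,4-bis(benzyloxy)-6-hydroxyphenyl]-3-{3-[2,4-bis(benzyloxy)-6-(methoxymethoxy)phenyl]-4-methoxyphenyl}propane-1,3-dione, via dilithium enolate-phenolate 17 (not isolated)
Conditions: 16, LiN(SiMe3)2 (3.5 equiv), THF, −78 → −10 °C; then 14, −78 °C → rt; aq. HCl
Reagents that add atoms: none
Why: Crossed Claisen condensation of the ketone enolate (as its phenolate dianion) with the unhindered, non-enolisable methyl benzoate gives the o-hydroxyaryl 1,3-diketone directly, driven by deprotonation of the product, without the hydrolysis and esterification a Baker–Venkataraman sequence would need.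

Step 8
Reactants: 18 1-[2,4-bis(benzyloxy)-6-hydroxyphenyl]-3-{3-[2,4-bis(benzyloxy)-6-(methoxymethoxy)phenyl]-4-methoxyphenyl}propane-1,3-dione
Product: 20 5,7-bis(benzyloxy)-2-{3-[2,4-bis(benzyloxy)-6-hydroxyphenyl]-4-methoxyphenyl}-4H-chromen-4-one, via MOM-protected flavone 19 (not isolated)
Conditions: conc. HCl, MeOH–THF, 55 °C
Reagents that add atoms: none
Why: Acid-catalysed cyclodehydration of the o-hydroxyaryl 1,3-diketone closes the flavone pyranone and the same acid methanolyses the MOM acetal (the order of the two events is immaterial), while the benzyl ethers should be stable under these mild conditions.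

Step 9
Reactants: 20 5,7-bis(benzyloxy)-2-{3-[2,4-bis(benzyloxy)-6-hydroxyphenyl]-4-methoxyphenyl}-4H-chromen-4-one; 21 4-methoxyphenylacetic acid
Product: 22 5,7-bis(benzyloxy)-2-(3-{4,6-bis(benzyloxy)-2-hydroxy-3-[(4-methoxyphenyl)acetyl]phenyl}-4-methoxyphenyl)-4H-chromen-4-one
Conditions: 21, BF3·OEt2 (as solvent), 60 °C; then aq. NaOAc
Reagents that add atoms: none
Why: BF3-mediated Friedel–Crafts acylation (O-acylation and Fries-type shift), the standard deoxybenzoin synthesis, should place the acyl group on the only open carbon ortho to the free hydroxyl, which is favoured by the boron chelate of the product, whereas the carbon between the two benzyloxy groups is more hindered.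

Step 10
Reactants: 22 5,7-bis(benzyloxy)-2-(3-{4,6-bis(benzyloxy)-2-hydroxy-3-[(4-methoxyphenyl)acetyl]phenyl}-4-methoxyphenyl)-4H-chromen-4-one
Product: 24 5,7-bis(benzyloxy)-8-{5-[5,7-bis(benzyloxy)-4-oxo-4H-chromen-2-yl]-2-methoxyphenyl}-3-(4-methoxyphenyl)-4H-chromen-4-one, via enaminone 23 (not isolated)
Conditions: Me2NCH(OMe)2, toluene, 90 °C
Reagents that add atoms: N,N-dimethylformamide dimethyl acetal, COC(OC)N(C)C
Why: Condensation of the activated methylene with the amide acetal gives an enaminone, and the single free hydroxyl then closes the pyranone by intramolecular addition–elimination with loss of dimethylamine, so only the 8-aryl isoflavone can form.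

Step 11
Reactants: 24 5,7-bis(benzyloxy)-8-{5-[5,7-bis(benzyloxy)-4-oxo-4H-chromen-2-yl]-2-methoxyphenyl}-3-(4-methoxyphenyl)-4H-chromen-4-one
Product: 25 8-[5-(5,7-dihydroxy-4-oxo-4H-chromen-2-yl)-2-methoxyphenyl]-5,7-dihydroxy-3-(4-methoxyphenyl)-4H-chromen-4-one (CNP0117905.0)
Conditions: H2 (1 atm), 10% Pd/C, THF–MeOH, rt
Reagents that add atoms: none
Why: Catalytic hydrogenolysis should cleave the four benzyl aryl ethers while the two methyl ethers stay, and at 1 atm with monitoring the chromone double bonds are expected to remain.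

**Compound list**
1 | 3,5-bis(benzyloxy)phenol | Oc1cc(OCc2ccccc2)cc(OCc2ccccc2)c1 | starting material
2 | 1,3-bis(benzyloxy)-5-(methoxymethoxy)benzene | COCOc1cc(OCc2ccccc2)cc(OCc2ccccc2)c1 | intermediate
3 | [2,4-bis(benzyloxy)-6-(methoxymethoxy)phenyl]lithium (formed in the flask) | [Li]c1c(OCOC)cc(OCc2ccccc2)cc1OCc1ccccc1 | intermediate
4 | 1,5-bis(benzyloxy)-2-iodo-3-(methoxymethoxy)benzene | COCOc1cc(OCc2ccccc2)cc(OCc2ccccc2)c1I | intermediate
5 | trichloroethylene | ClC=C(Cl)Cl | starting material
6 | dichloroethyne (formed in the flask) | ClC#CCl | intermediate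
7 | (E)-1,2-dichloro-1-methoxyethene | CO/C(Cl)=C\Cl | intermediate
8 | chloro(methoxy)ethyne (formed in the flask) | COC#CCl | intermediate
9 | lithium methoxyacetylide (formed in the flask) | COC#C[Li] | intermediate
10 | methoxyethynylzinc chloride (formed in the flask) | COC#C[Zn]Cl | intermediate
11 | 1,5-bis(benzyloxy)-2-(methoxyethynyl)-3-(methoxymethoxy)benzene | COC#Cc1c(OCOC)cc(OCc2ccccc2)cc1OCc1ccccc1 | intermediate
12 | methyl coumalate (methyl 2-oxo-2H-pyran-5-carboxylate) | COC(=O)C1=COC(=O)C=C1 | starting material
13 | methyl 7-[2,4-bis(benzyloxy)-6-(methoxymethoxy)phenyl]-8-methoxy-3-oxo-2-oxabicyclo[2.2.2]octa-5,7-diene-6-carboxylate (racemic, one enantiomer drawn; formed in the flask) | O=C1O[C@@H]2C(C(=O)OC)=C[C@H]1C(OC)=C2c3c(OCOC)cc(OCc4ccccc4)cc3OCc5ccccc5 | intermediate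
14 | methyl 3-[2,4-bis(benzyloxy)-6-(methoxymethoxy)phenyl]-4-methoxybenzoate | COC(=O)c1ccc(OC)c(c1)-c1c(OCOC)cc(OCc2ccccc2)cc1OCc1ccccc1 | intermediate
15 | 1-(2,4,6-trihydroxyphenyl)ethanone | CC(=O)c1c(O)cc(O)cc1O | starting material
16 | 1-[2,4-bis(benzyloxy)-6-hydroxyphenyl]ethanone | CC(=O)c1c(O)cc(OCc2ccccc2)cc1OCc1ccccc1 | intermediate
17 | dilithium 3,5-bis(benzyloxy)-2-(1-oxidoethenyl)phenolate (formed in the flask) | [Li+].[Li+].C=C([O-])c1c([O-])cc(OCc2ccccc2)cc1OCc1ccccc1 | intermediate
18 | 1-[2,4-bis(benzyloxy)-6-hydroxyphenyl]-3-{3-[2,4-bis(benzyloxy)-6-(methoxymethoxy)phenyl]-4-methoxyphenyl}propane-1,3-dione (keto–enol mixture, diketo form drawn) | COCOc1cc(OCc2ccccc2)cc(OCc2ccccc2)c1-c1cc(ccc1OC)C(=O)CC(=O)c1c(O)cc(OCc2ccccc2)cc1OCc1ccccc1 | intermediate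
19 | 5,7-bis(benzyloxy)-2-{3-[2,4-bis(benzyloxy)-6-(methoxymethoxy)phenyl]-4-methoxyphenyl}-4H-chromen-4-one (formed in the flask) | COCOc1cc(OCc2ccccc2)cc(OCc2ccccc2)c1-c1cc(ccc1OC)-c1cc(=O)c2c(OCc3ccccc3)cc(OCc3ccccc3)cc2o1 | intermediate
20 | 5,7-bis(benzyloxy)-2-{3-[2,4-bis(benzyloxy)-6-hydroxyphenyl]-4-methoxyphenyl}-4H-chromen-4-one | Oc1cc(OCc2ccccc2)cc(OCc2ccccc2)c1-c1cc(ccc1OC)-c1cc(=O)c2c(OCc3ccccc3)cc(OCc3ccccc3)cc2o1 | intermediate
21 | 4-methoxyphenylacetic acid | COc1ccc(CC(=O)O)cc1 | starting material
22 | 5,7-bis(benzyloxy)-2-(3-{4,6-bis(benzyloxy)-2-hydroxy-3-[(4-methoxyphenyl)acetyl]phenyl}-4-methoxyphenyl)-4H-chromen-4-one | COc1ccc(CC(=O)c2c(O)c(-c3cc(ccc3OC)-c3cc(=O)c4c(OCc5ccccc5)cc(OCc5ccccc5)cc4o3)c(OCc3ccccc3)cc2OCc2ccccc2)cc1 | intermediate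
23 | 5,7-bis(benzyloxy)-2-(3-{4,6-bis(benzyloxy)-3-[3-(dimethylamino)-2-(4-methoxyphenyl)prop-2-enoyl]-2-hydroxyphenyl}-4-methoxyphenyl)-4H-chromen-4-one (alkene geometry not defined; formed in the flask) | COc1ccc(C(=CN(C)C)C(=O)c2c(O)c(-c3cc(ccc3OC)-c3cc(=O)c4c(OCc5ccccc5)cc(OCc5ccccc5)cc4o3)c(OCc3ccccc3)cc2OCc2ccccc2)cc1 | intermediate
24 | 5,7-bis(benzyloxy)-8-{5-[5,7-bis(benzyloxy)-4-oxo-4H-chromen-2-yl]-2-methoxyphenyl}-3-(4-methoxyphenyl)-4H-chromen-4-one | COc1ccc(-c2coc3c(-c4cc(-c5cc(=O)c6c(OCc7ccccc7)cc(OCc7ccccc7)cc6o5)ccc4OC)c(OCc4ccccc4)cc(OCc4ccccc4)c3c2=O)cc1 | intermediate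
25 | 8-[5-(5,7-dihydroxy-4-oxo-4H-chromen-2-yl)-2-methoxyphenyl]-5,7-dihydroxy-3-(4-methoxyphenyl)-4H-chromen-4-one | COc1ccc(-c2coc3c(-c4cc(-c5cc(=O)c6c(O)cc(O)cc6o5)ccc4OC)c(O)cc(O)c3c2=O)cc1 | target

**Count**
Total steps: 11. Longest linear sequence: 9 steps (steps 1, 2, 4, 5, 7, 8, 9, 10, 11 from compound 1); steps 3 and 6 are one-step side branches.

**Steps most likely to fail**

Step 5. The cycloaddition may be too slow at the alkyne carbon that carries the doubly ortho-substituted aryl group. Thermal self-reaction of the pyrone, or hydration and oligomerisation of the ynol ether, could then overtake it, and partial loss of regiocontrol would give the isomeric benzoate. Fallback: setting out from iodide 4, a Suzuki–Miyaura coupling with commercial [2-methoxy-5-(methoxycarbonyl)phenyl]boronic acid (Pd(OAc)2, SPhos, K3PO4, toluene–H2O, 90 °C) would give biaryl ester 14 directly and rejoin the route there. Ring B then arrives ready-made, steps 3 and 4 are not needed, and no new compound arises (F0).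

Step 9. Hot BF3·OEt2 may cleave or shift benzyl groups, and the acyl group may enter para to the hydroxyl (between the two benzyloxy groups) instead of ortho. Fallback: setting out from phenol 20, a Houben–Hoesch reaction with 4-methoxyphenylacetonitrile (ZnCl2, HCl gas, Et2O–CH2Cl2, 0 °C) would give the deoxybenzoin ketiminium chloride F1 (the C=NH2+ Cl− analogue of 22). Hydrolysis in warm aqueous methanol then comes back to deoxybenzoin 22. The cold protic conditions spare benzyl ethers and the bulkier nitrilium electrophile further disfavours the crowded para site.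

Step 4. The cross-coupling may be sluggish at the hindered, electron-rich iodide so that the zinc acetylide decomposes first, and the ynol ether may be hydrated to the arylacetate during isolation. Fallback: setting out from arene 2 through aryllithium 3 (generated as in step 2), acylation with N,2-dimethoxy-N-methylacetamide would give 1-[2,4-bis(benzyloxy)-6-(methoxymethoxy)phenyl]-2-methoxyethanone F2. Enolisation and triflation (LiN(SiMe3)2, PhNTf2, THF, −78 °C) would convert it into (Z)-1-[2,4-bis(benzyloxy)-6-(methoxymethoxy)phenyl]-2-methoxyethenyl trifluoromethanesulfonate F3. Anti elimination with KOt-Bu (THF, −78 °C → rt) would deliver ynol ether 11, where the route resumes; no cross-coupling and no iodide are needed.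

**Further compounds**
F0 | step 5 | none | none
F1 | step 9 | 1-{2,4-bis(benzyloxy)-5-[5-(5,7-bis(benzyloxy)-4-oxo-4H-chromen-2-yl)-2-methoxyphenyl]-6-hydroxyphenyl}-2-(4-methoxyphenyl)ethaniminium chloride | COc1ccc(CC(=[NH2+])c2c(O)c(-c3cc(ccc3OC)-c3cc(=O)c4c(OCc5ccccc5)cc(OCc5ccccc5)cc4o3)c(OCc3ccccc3)cc2OCc2ccccc2)cc1.[Cl-]
F2 | step 4 | 1-[2,4-bis(benzyloxy)-6-(methoxymethoxy)phenyl]-2-methoxyethanone | COCC(=O)c1c(OCOC)cc(OCc2ccccc2)cc1OCc1ccccc1
F3 | step 4 | (Z)-1-[2,4-bis(benzyloxy)-6-(methoxymethoxy)phenyl]-2-methoxyethenyl trifluoromethanesulfonate | CO/C=C(\OS(=O)(=O)C(F)(F)F)c1c(OCOC)cc(OCc2ccccc2)cc1OCc1ccccc1
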